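## Structural features

The target contains three 2-aryl-2,3-dihydrobenzofurans. Ring system A carries a 4-hydroxyphenyl group at C2 and an (E)-3,4-dihydroxystyryl group at C4; the central ring system B carries a 4-hydroxyphenyl group at C2; ring system C carries a 4-hydroxyphenyl group at C2 and a 3,5-dihydroxyphenyl group at C3. The three are joined by two sp3–sp2 bonds: C3 of A to C4 of the benzo ring of B, and C3 of B to C4 of the benzo ring of C. The benzo ring of B is therefore 1,2,3,5-tetrasubstituted, with carbon at the adjacent positions C3a and C4 and oxygen at C6 (free hydroxyl) and C7a (ring oxygen). Six stereocentres form three vicinal trans pairs, (2R,3R) in A, (2S,3S) in B and (2R,3R) in C; arene rings separate the pairs, so each needs its own source of absolute configuration. The molecule is fragile: ten phenols including a catechol, three benzylic C2–O bonds that ionise in acid, and a stilbene beside ring A that can close a seven-membered ring onto the 3,5-dioxygenated benzo ring of B once a benzylic cation forms (the C2 cation of B can do the same onto the resorcinol ring of C). Strong acid and hydrogenolysis are therefore excluded at the end. In every precursor of ring A that has a carbonyl on C3, that carbon is α to the carbonyl and β to the ring oxygen, so base can epimerise it or open the furan ring. The real difficulty is the benzo ring of B, flanked by two bulky sp3 substituents. The key step uses its oxygenation pattern: O at C6 and C7a and C at C3a and C4 is what a folded 1,3,5-triketone gives, with C4 from the carbonyl bonded to C3 of ring A, C6 and C7a from the other two carbonyls, and C3a from the terminal methylene that carries the future C3 of ring B.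

## Logic of the disconnections

30 ⇒ 29. The nine aryl O–Si bonds are cut. The last step must be neither acidic nor reductive, and fluoride cleavage meets this. All phenols other than the two of ring B are thereby carried as one kind of ether. The forward demand is a silyl group that survives amide bases, aqueous carbonate and dilute acid, hence triisopropylsilyl throughout.

29 ⇒ 28. The O1–C2 bond of ring B is cut. C2 is a para-oxygenated benzylic carbon that ionises easily, and the C7a hydroxyl is delivered by the preceding step in the ortho position. The configuration at C2 then need not be controlled earlier, so either epimer of the methoxy-bearing carbon serves. The forward step must keep the cation short-lived so that oxygen (five-membered ring) and not carbon (seven-membered ring) captures it.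

28 ⇒ 27. The C3a–C4 bond of the benzo ring of B is cut, with rehydration and ketonisation of C6 and C7a. This turns the tetrasubstituted benzene and both sp3–sp2 links into a linear chain between two complete halves. The forward step must achieve an aldol condensation between two hindered termini under base mild enough for C3 of ring A and for the silyl ethers.

27 ⇒ 26 ⇒ 10 + 25. The C1–C2 bond of the octane chain (future C4–C5 of ring B) is cut at the aldehyde oxidation level, followed by an oxidation. The terminal methyl of 25 is where its dianion forms, and an aldehyde accepts a carbanion faster than it gives up its α-hydrogen. This divides the molecule into two halves of similar size. The forward step needs the correct dianion regiochemistry and low temperature.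

25 ⇒ 24 ⇒ 17 + 23. The acetyl C–C bond and the aryl–C bond at the future C3 of ring B are cut. That carbon is β to a ketone, so a catalyst-controlled conjugate arylation can set it independently of the stereocentres of ring C. The forward step needs a chiral rhodium catalyst free of achiral diene and must tolerate a hindered boronic acid; 23 is used racemic and in excess.

17 ⇒ 16 ⇒ 15 ⇒ 14 ⇒ 13 ⇒ 11 + 12, and 11 ⇒ 5. The C–B bond, two O–Si bonds, one ring bond of the 3,5-dioxygenated phenyl group, the chain bond to 12 and one oxidation level are cut. The aryl group on C3 of ring C is itself a 5-substituted resorcinol, a folded triketone grown from the C3 carbonyl. Ring C therefore comes from the same intermediate as ring A, and the key reaction is rehearsed in its easy form. The triflate must survive these steps.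

10 ⇒ 9 ⇒ 5 + 8. The aryl–vinyl bond at C4 of ring A is cut and the oxidation level adjusted. The triflate of 5 is a cross-coupling handle at exactly this carbon, and the stilbene arrives with defined (E) geometry.

5 ⇒ 4 ⇒ 3 ⇒ 2 ⇒ 1. The C3–C3a bond is cut (a 1,2-shift of the benzo carbon from the carbonyl carbon of a chromanone), preceded by a resolution, an O–S bond and two O–Si bonds. One resolved intermediate then supplies the (2R,3R) configuration of both outer rings. The forward step must transfer C2 unchanged, and the (2R) enantiomer of the chromanone must be obtained.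

23 ⇒ 21 + 22, 21 ⇒ 20 ⇒ 19 ⇒ 18, and 8 ⇒ 7 ⇒ 6. The enone C=C (cross-metathesis), an O–CH3 bond, a C–C bond to a vinyl group and an O–Si bond are cut; for 8, a C=C and two O–Si bonds. These lead to simple commercial hydroxybenzaldehydes.

## Other disconnections considered

Alternative 1: The cut is the C3–C3a bond of every dihydrobenzofuran, each furan ring being traced to the pyranone of a 2-arylchroman-4-one derived from 1. In the forward key step the (2R) ketone A1 is treated with PhI(OAc)2 and acid in trimethyl orthoformate; the benzo carbon moves from the carbonyl carbon to C3, the six-membered ring contracts, and the trans ester triflate A2 results.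
- In its favour: the source is cheap, C2 is transferred without change, the trans ring is obtained directly, and A2 carries an ester at C3 and a triflate at C4.
- Against it as the governing idea here: it forms no bond between the ring systems. Ring B would need a chromanone that already carries C3 of ring A at its 5-position, and its ring-contracted C3 carboxyl would have to be exchanged for the aryl carbon of ring C with retention. Three esters would have to become sp3–sp2 links, for which an ester offers no configurationally safe method. Ring B also needs the opposite (2S) series, and migration of the electron-rich 2-aryl group competes with the wanted shift.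
- Comparison: for the two outer rings this alternative is the equal of the chosen plan, which obtains 5, the silyl analogue of A2, by this same reaction. In fidelity at C2 it is better than any stereo-defining step of the plan, because it is stereospecific. The plans differ at ring B: the chosen one converts the two C3 carbonyl groups left by the ring contraction into the benzo ring of B by aldol chemistry, while the alternative has no counterpart for that ring and would be longer once the inter-ring bonds are counted.

Alternative 2: The cut is the three C2–aryl bonds. All three 4-oxyphenyl groups are left off until the end, and a preformed tris-dihydrobenzofuran carries a carboxylic acid at each C2. In the forward key step these acids and an aryl bromide are coupled under visible light with an iridium photocatalyst and a nickel bipyridine catalyst. Each acid loses CO2, the α-oxy radical at C2 is captured by nickel and arylated on the face away from the C3 substituent, and the octamethyl ether A3 with chloride at C4 of ring A is formed.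
- In its favour: three identical groups come from one reagent in one operation, and C2 configuration need not be carried through earlier steps. Ring B is not closed through a benzylic cation, so the seven-membered-ring hazard of an acid step is absent; on this point the alternative is the better of the two.
- Against it here: three radical couplings must succeed on one molecule, each with its own substrate-controlled facial choice. The aryl chloride must stay inert to low-valent nickel and then undergo a Heck reaction as a hindered chloride. Eight methyl ethers must be removed from an acid-sensitive polyphenol. Above all, the substrate already contains the tetrasubstituted benzo ring of B, both sp3–sp2 links and all three C3 centres, so the hardest part is moved into the precursor.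
- Comparison: structurally the chosen plan makes that ring and its links in the key step, while the alternative presupposes them. Mechanistically it is radical and nickel chemistry against enolate chemistry. Over the last three steps the alternative is equal or shorter, but the route to its substrate should be at least as long as the whole chosen plan.

Alternative 3: The cut is the C2–C3 bond of both outer rings at once. Two diaryl diazo groups, made in the flask from the corresponding hydrazones, are decomposed by a chiral tetracarboxylate of divalent rhodium. Each carbene inserts into the benzylic C–H bond of the neighbouring aryl 4-methoxybenzyl ether, closing both outer furan rings and giving A4. In A4, C3 of each outer ring is as in the target and C2 is epimeric (cis rings), so an acid equilibration at both C2 centres and conversion of the silyloxymethyl group into the styryl group must follow.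
- In its favour: the absolute configuration of both outer C3 centres comes from a catalyst, with no resolution and no loss of half of the material; here it is better than the chosen plan. Two rings are closed in one step, and diaryl carbenes tolerate ethers and arenes.
- Against it here: the hydrazones must be formed on benzophenones with two ortho substituents. The insertions occur on a substrate that already holds the (2S,3S) centres of ring B, so each is a case of double stereodifferentiation. The cis products need two ionisations at C2 on a molecule prone to seven-membered ring closure, and three further steps are needed for the stilbene. As in alternative 2, ring B with its four substituents must exist beforehand.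
- Comparison: in the kind of acid step needed the two plans are equal, but the chosen plan needs it once and the alternative twice. The alternative places its risk in two late insertions on the most valuable intermediate, the chosen plan in an early ring contraction on inexpensive material. In step count the alternative is similar or longer once ring B and the stilbene are included.

Key step: step 22

Conventions and assumptions:
- TIPS = Si(i-Pr)3; TIPSO = triisopropylsilyloxy.
- Unit A = the 2,3-trans-(2R)-4-[(E)-3,4-bis(TIPSO)styryl]-6-TIPSO-2-(4-TIPSO-phenyl)-2,3-dihydrobenzofuran-3-yl group of 10. Its C3 keeps the spatial arrangement of 10 throughout; the descriptor is 3R or 3S according to the priority of the attached carbon.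
- Unit C = the (2R,3R)-3-[3,5-bis(TIPSO)phenyl]-6-TIPSO-2-(4-TIPSO-phenyl)-2,3-dihydrobenzofuran-4-yl group of 17.
- Remark on the chemistry: the configuration of the target is read from its line notation as (2R,3R) in rings A and C and (2S,3S) in ring B.
- Remark on the chemistry: the methoxy-bearing benzylic carbon is carried as both epimers from 20 to 28, and the carbinol carbons of 13 and 26 likewise, because these centres are destroyed in steps 11, 21 and 23.

## Route

Step 1
Reactants: 1 naringenin (racemic)
Product: 2 rac-5-hydroxy-7-TIPSO-2-(4-TIPSO-phenyl)chroman-4-one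
Conditions: i-Pr3SiCl (2.2 equiv), imidazole, DMF, 0 → 25 °C
Reagents that add atoms: chlorotriisopropylsilane, CC(C)[Si](Cl)(C(C)C)C(C)C
Why: Silylation of phenols; the 5-hydroxyl is hydrogen-bonded to the C4 carbonyl and stays free, so only the 7- and 4′-oxygens react. The bulky silyl group is chosen to survive amide bases, carbonate and dilute acid and to leave with fluoride at the end.

Step 2
Reactants: 2 rac-5-hydroxy-7-TIPSO-2-(4-TIPSO-phenyl)chroman-4-one
Product: 3 rac-4-oxo-7-TIPSO-2-(4-TIPSO-phenyl)chroman-5-yl triflate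
Conditions: Tf2O, pyridine, CH2Cl2, −20 → 0 °C
Reagents that add atoms: trifluoromethanesulfonic anhydride, O=S(=O)(OS(=O)(=O)C(F)(F)F)C(F)(F)F
Why: O-Sulfonylation of the remaining phenol, much faster than enol triflate formation with pyridine as base; it installs the cross-coupling handle at the carbon that becomes C4 of both outer dihydrobenzofurans.

Step 3
Reactants: 3 rac-4-oxo-7-TIPSO-2-(4-TIPSO-phenyl)chroman-5-yl triflate
Product: 4 (2R)-4-oxo-7-TIPSO-2-(4-TIPSO-phenyl)chroman-5-yl triflate
Conditions: RuCl[(S,S)-TsDPEN](p-cymene) (1 mol%), HCO2H/Et3N (5:2), EtOAc, 25 °C, stopped a little beyond half conversion; chromatography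
Reagents that add atoms: none
Why: Kinetic resolution by Noyori–Ikariya asymmetric transfer hydrogenation: the (S,S) complex of divalent ruthenium forms (4S) benzylic carbinols, and with the inherent preference for the 2,4-cis alcohol this is matched only for the (2S) ketone, so that ketone should be reduced away to the (2S,4S) alcohol and the (2R) ketone 4 should remain. The medium is too weakly basic to open the pyranone, so C2 is not scrambled.

Step 4
Reactants: 4 (2R)-4-oxo-7-TIPSO-2-(4-TIPSO-phenyl)chroman-5-yl triflate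
Product: 5 methyl (2R,3R)-6-TIPSO-2-(4-TIPSO-phenyl)-4-(triflyloxy)-2,3-dihydrobenzofuran-3-carboxylate (2,3-trans)
Conditions: PhI(OAc)2 (1.3 equiv), H2SO4 (cat.), HC(OMe)3, 25 °C
Reagents that add atoms: trimethyl orthoformate, COC(OC)OC
Why: Oxidative ring contraction of a flavanone with hypervalent iodine: the enol ether formed in the orthoformate is attacked at C3 by the trivalent iodine reagent, and loss of iodobenzene is coupled to a 1,2-shift of the benzo carbon from the ketal carbon to C3, the former carbonyl carbon ending as the methyl ester. C2 is not involved, so its configuration is carried over, and the trans ester (also the thermodynamic isomer) should result; the silyloxy group makes the 2-aryl ring a weaker competitor for migration than an alkoxy group would.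

Step 5
Reactants: 6 3,4-dihydroxybenzaldehyde
Product: 7 3,4-bis(TIPSO)benzaldehyde
Conditions: i-Pr3SiCl (2.5 equiv), imidazole, DMF, 25 → 40 °C
Reagents that add atoms: chlorotriisopropylsilane, CC(C)[Si](Cl)(C(C)C)C(C)C
Why: Silylation of both catechol oxygens; the second, crowded silylation is driven by excess reagent and gentle warming.

Step 6
Reactants: 7 3,4-bis(TIPSO)benzaldehyde
Product: 8 3,4-bis(TIPSO)styrene
Conditions: Ph3PCH3Br, n-BuLi, THF, 0 °C; then 7, 0 → 25 °C
Reagents that add atoms: methyltriphenylphosphonium bromide, C[P+](c1ccccc1)(c1ccccc1)c1ccccc1.[Br-]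
Why: Wittig methylenation of an aryl aldehyde with a non-stabilised ylide; no alkoxide is present that could attack the silyl ethers.

Step 7
Reactants: 5 methyl (2R,3R)-6-TIPSO-2-(4-TIPSO-phenyl)-4-(triflyloxy)-2,3-dihydrobenzofuran-3-carboxylate; 8 3,4-bis(TIPSO)styrene
Product: 9 methyl (2R,3R)-4-[(E)-3,4-bis(TIPSO)styryl]-6-TIPSO-2-(4-TIPSO-phenyl)-2,3-dihydrobenzofuran-3-carboxylate (2,3-trans)
Conditions: Pd(OAc)2 (5 mol%), P(o-tol)3, n-Bu4NBr, Et3N, DMF, 90 °C
Reagents that add atoms: none
Why: Mizoroki–Heck reaction of the aryl triflate with the styrene; bromide keeps palladium on the neutral pathway, so the aryl group adds to the terminal alkene carbon and syn β-hydride elimination gives the (E)-stilbene. Triethylamine is too weak to enolise the ester at C3.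

Step 8
Reactants: 9 methyl (2R,3R)-4-[(E)-3,4-bis(TIPSO)styryl]-6-TIPSO-2-(4-TIPSO-phenyl)-2,3-dihydrobenzofuran-3-carboxylate
Product: 10 (2R,3R)-4-[(E)-3,4-bis(TIPSO)styryl]-6-TIPSO-2-(4-TIPSO-phenyl)-2,3-dihydrobenzofuran-3-carbaldehyde (2,3-trans)
Conditions: i-Bu2AlH (1.1 equiv), toluene, −78 °C; MeOH, then aqueous Rochelle salt
Reagents that add atoms: none
Why: Partial reduction of a hindered ester: the aluminium hemiacetal is stable at −78 °C and releases the aldehyde only on work-up. No base is present, so C3 (α to the carbonyl, β to the ring oxygen) is untouched.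

Step 9
Reactants: 5 methyl (2R,3R)-6-TIPSO-2-(4-TIPSO-phenyl)-4-(triflyloxy)-2,3-dihydrobenzofuran-3-carboxylate
Product: 11 (2R,3R)-3-formyl-6-TIPSO-2-(4-TIPSO-phenyl)-2,3-dihydrobenzofuran-4-yl triflate (2,3-trans)
Conditions: i-Bu2AlH (1.1 equiv), toluene, −78 °C; MeOH, then aqueous Rochelle salt
Reagents that add atoms: none
Why: The same partial ester reduction as in step 8; the aryl triflate is inert to the hydride at −78 °C.

Step 10
Reactants: 11 (2R,3R)-3-formyl-6-TIPSO-2-(4-TIPSO-phenyl)-2,3-dihydrobenzofuran-4-yl triflate; 12 pentane-2,4-dione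
Product: 13 6-hydroxy-6-[(2R,3S)-6-TIPSO-2-(4-TIPSO-phenyl)-4-(triflyloxy)-2,3-dihydrobenzofuran-3-yl]hexane-2,4-dione (2,3-trans, both C6 epimers)
Conditions: 12 (3 equiv), LiN(i-Pr)2 (6 equiv), THF, 0 °C; −78 °C, then 11; AcOH, −78 °C
Reagents that add atoms: none
Why: Aldol addition of a β-diketone dianion, which reacts at its terminal carbon; at −78 °C addition to the aldehyde outruns removal of its α-hydrogen. The carbinol configuration is irrelevant because it is oxidised next.

Step 11
Reactants: 13 6-hydroxy-6-[(2R,3S)-6-TIPSO-2-(4-TIPSO-phenyl)-4-(triflyloxy)-2,3-dihydrobenzofuran-3-yl]hexane-2,4-dione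
Product: 15 (2R,3R)-3-(3,5-dihydroxyphenyl)-6-TIPSO-2-(4-TIPSO-phenyl)-2,3-dihydrobenzofuran-4-yl triflate (2,3-trans), via triketone 14 (not isolated)
Conditions: Dess–Martin periodinane, NaHCO3, CH2Cl2, 0 → 25 °C; aqueous Na2S2O3 wash, solvent exchange; then K2CO3, THF/H2O (4:1), 25 °C; citric acid to pH 5
Reagents that add atoms: none
Why: Dess–Martin oxidation gives the 1,3,5-triketone, and mild base closes it by aldol condensation of the terminal methyl carbon onto the carbonyl next to C3 (6-(enolendo)-exo-trig); dehydration and enolisation then give the 5-substituted resorcinol, which is the 3,5-dihydroxyphenyl group of ring C. This is the unhindered, well-precedented form of the key reaction and serves as its rehearsal.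

Step 12
Reactants: 15 (2R,3R)-3-(3,5-dihydroxyphenyl)-6-TIPSO-2-(4-TIPSO-phenyl)-2,3-dihydrobenzofuran-4-yl triflate
Product: 16 (2R,3R)-3-[3,5-bis(TIPSO)phenyl]-6-TIPSO-2-(4-TIPSO-phenyl)-2,3-dihydrobenzofuran-4-yl triflate
Conditions: i-Pr3SiCl (2.5 equiv), imidazole, DMF, 25 °C
Reagents that add atoms: chlorotriisopropylsilane, CC(C)[Si](Cl)(C(C)C)C(C)C
Why: Silylation of the two new phenols, so that ring C carries the same protecting group as the rest.

Step 13
Reactants: 16 (2R,3R)-3-[3,5-bis(TIPSO)phenyl]-6-TIPSO-2-(4-TIPSO-phenyl)-2,3-dihydrobenzofuran-4-yl triflate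
Product: 17 [(2R,3R)-3-[3,5-bis(TIPSO)phenyl]-6-TIPSO-2-(4-TIPSO-phenyl)-2,3-dihydrobenzofuran-4-yl]boronic acid
Conditions: B2(OH)4 (3 equiv), Pd(OAc)2 (5 mol%), XPhos (10 mol%), KOAc, EtOH, 80 °C
Reagents that add atoms: tetrahydroxydiboron, OB(O)B(O)O
Why: Miyaura-type borylation of the aryl triflate with tetrahydroxydiboron, which gives the boronic acid directly. The bulky biarylphosphine permits oxidative addition beside the substituted C3a, and acetate in ethanol does not attack aryl silyl ethers.

Step 14
Reactants: 18 4-hydroxybenzaldehyde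
Product: 19 4-TIPSO-benzaldehyde
Conditions: i-Pr3SiCl (1.1 equiv), imidazole, DMF, 25 °C
Reagents that add atoms: chlorotriisopropylsilane, CC(C)[Si](Cl)(C(C)C)C(C)C
Why: Silylation of the phenol.

Step 15
Reactants: 19 4-TIPSO-benzaldehyde
Product: 20 rac-1-(4-TIPSO-phenyl)prop-2-en-1-ol
Conditions: CH2=CHMgBr, THF, −20 → 0 °C; aqueous NH4Cl
Reagents that add atoms: vinylmagnesium bromide, C=C[Mg]Br
Why: Grignard 1,2-addition to the aldehyde; the racemic carbinol is acceptable because this carbon is ionised in step 23.

Step 16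
Reactants: 20 rac-1-(4-TIPSO-phenyl)prop-2-en-1-ol
Product: 21 rac-1-(1-methoxyprop-2-en-1-yl)-4-TIPSO-benzene
Conditions: NaH, MeI, THF, 0 → 25 °C
Reagents that add atoms: iodomethane, CI
Why: Williamson ether synthesis; the methyl ether protects the carbinol through the base and oxidation steps and later serves as the leaving group.

Step 17
Reactants: 21 rac-1-(1-methoxyprop-2-en-1-yl)-4-TIPSO-benzene; 22 but-3-en-2-one
Product: 23 rac-(E)-5-methoxy-5-(4-TIPSO-phenyl)pent-3-en-2-one
Conditions: 22 (4 equiv), second-generation Hoveyda–Grubbs catalyst (5 mol%), CH2Cl2, 40 °C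
Reagents that add atoms: none
Why: Olefin cross-metathesis between a terminal allylic ether and an electron-poor enone used in excess; the conjugated product is formed as the (E)-isomer.

Step 18
Reactants: 17 [(2R,3R)-3-[3,5-bis(TIPSO)phenyl]-6-TIPSO-2-(4-TIPSO-phenyl)-2,3-dihydrobenzofuran-4-yl]boronic acid; 23 rac-(E)-5-methoxy-5-(4-TIPSO-phenyl)pent-3-en-2-one
Product: 24 (4R)-5-methoxy-4-(unit C)-5-(4-TIPSO-phenyl)pentan-2-one (both C5 epimers)
Conditions: [Rh(OH)((S)-binap)]2 (5 mol% Rh), 23 (2.5 equiv), dioxane/H2O (10:1), 50 °C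
Reagents that add atoms: none
Why: Hayashi–Miyaura reaction: the aryl–rhodium species adds to the enone and water releases the ketone; with the (S)-bisphosphine the aryl group should go to the α-si face of the (E)-enone, which sets the (4R) centre, the future C3 of ring B. A complex free of cyclooctadiene is used so that no achiral diene–rhodium species competes. The racemic enone is in excess so that the catalyst can consume the enantiomer matched to it; both epimers at the methoxy carbon are acceptable.

Step 19
Reactants: 24 (4R)-5-methoxy-4-(unit C)-5-(4-TIPSO-phenyl)pentan-2-one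
Product: 25 (6R)-7-methoxy-6-(unit C)-7-(4-TIPSO-phenyl)heptane-2,4-dione (both C7 epimers)
Conditions: LiN(i-Pr)2 (1.1 equiv), THF, −78 °C; MeC(O)N(OMe)Me (2 equiv), −78 → 0 °C; aqueous NH4Cl
Reagents that add atoms: N-methoxy-N-methylacetamide, CC(=O)N(C)OC
Why: Claisen-type C-acylation of the kinetic, methyl-side lithium enolate with a Weinreb amide. The chelated tetrahedral adduct persists until work-up, so the acidic β-diketone does not appear while enolate is still present and cannot quench it.

Step 20
Reactants: 25 (6R)-7-methoxy-6-(unit C)-7-(4-TIPSO-phenyl)heptane-2,4-dione; 10 (2R,3R)-4-[(E)-3,4-bis(TIPSO)styryl]-6-TIPSO-2-(4-TIPSO-phenyl)-2,3-dihydrobenzofuran-3-carbaldehyde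
Product: 26 (7R)-1-hydroxy-8-methoxy-1-(unit A)-7-(unit C)-8-(4-TIPSO-phenyl)octane-3,5-dione (epimers at C1 and C8)
Conditions: 25, LiN(i-Pr)2 (2.2 equiv), THF, −78 → 0 °C; −78 °C, then 10 (1.1 equiv); AcOH, −78 °C
Reagents that add atoms: none
Why: Aldol addition of the β-diketone dianion: the second deprotonation occurs at the methyl group and not at the methylene beside the branched carbon, and this terminal carbanion adds to the aldehyde faster than it removes the hydrogen at C3 of unit A. An ester or amide at that position would add more slowly and could instead be enolised and opened by β-elimination of the ring oxygen. The new carbinol centre is oxidised next.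

Step 21
Reactants: 26 (7R)-1-hydroxy-8-methoxy-1-(unit A)-7-(unit C)-8-(4-TIPSO-phenyl)octane-3,5-dione
Product: 27 (7R)-8-methoxy-1-(unit A)-7-(unit C)-8-(4-TIPSO-phenyl)octane-1,3,5-trione (both C8 epimers)
Conditions: Dess–Martin periodinane, NaHCO3, CH2Cl2, 0 → 25 °C
Reagents that add atoms: none
Why: Dess–Martin oxidation of the secondary alcohol to the third ketone under buffered, non-basic conditions that leave the stilbene, the silyl ethers and the benzylic methyl ether alone. The triketone is handled as its enol tautomers and used promptly.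

Step 22
Reactants: 27 (7R)-8-methoxy-1-(unit A)-7-(unit C)-8-(4-TIPSO-phenyl)octane-1,3,5-trione
Product: 28 4-[(1S)-2-methoxy-1-(unit C)-2-(4-TIPSO-phenyl)ethyl]-5-(unit A)benzene-1,3-diol (both epimers at the methoxy carbon)
Conditions: K2CO3 (3 equiv), degassed THF/H2O (4:1), 25 °C; then aqueous citric acid to pH 5
Reagents that add atoms: none
Why: In aqueous carbonate 27 is present as enolates delocalised over C1–C5 of the octane chain; the C6 methylene is deprotonated reversibly, its carbon adds to the C1 carbonyl (the one bonded to C3 of unit A), and loss of water followed by enolisation of the C3 and C5 carbonyls gives the aromatic ring, which pulls the equilibria to the product. The closest known reaction is the base-mediated aldol cyclisation of 1,3,5-triketones made from β-diketone dianions to 5-substituted resorcinols, of which step 11 is the methyl-terminated case. The ring that closes is the six-membered carbocycle C1–C6, by a 6-(enolendo)-exo-trig aldol that forms the C6–C1 bond, which is C3a–C4 of ring B. No stereocentre is created; C7 is β to the C5 carbonyl and cannot epimerise, and C3 of unit A is shielded because C1 belongs to an enolised β-dicarbonyl unit, so removing its hydrogen would need a cross-conjugated dianion, and any epimerisation would return to the trans ring. The selectivity needed is between aldol modes: attack of C3 of unit A on the C5 carbonyl gives a quaternary aldol that cannot aromatise and reverts, attack by C2 or C4 would give four-membered rings, and oxygen cyclisation to a 4-pyranone needs acid, so only the C6-to-C1 closure is productive. Carbonate at room temperature is chosen because it maintains the enolate equilibria but spares aryl silyl ethers and does not cleave the triketone by retro-Claisen reaction as hydroxide or alkoxide would. The product is a free resorcinol whose new hydroxyl at the future C7a sits ortho to the branched carbon, placed for step 23.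

Step 23
Reactants: 28 4-[(1S)-2-methoxy-1-(unit C)-2-(4-TIPSO-phenyl)ethyl]-5-(unit A)benzene-1,3-diol
Product: 29 (2S,3S)-4-(unit A)-3-(unit C)-2-(4-TIPSO-phenyl)-2,3-dihydrobenzofuran-6-ol
Conditions: CF3CO2H (2 equiv), CH2Cl2, −20 → 0 °C; Et3N quench
Reagents that add atoms: none
Why: Acid ionises the para-silyloxybenzylic methyl ether of either epimer to one planar cation, which the ortho phenol captures in a five-membered ring closure; attack anti to the aryl group on C3 gives the 2,3-trans ring, which is also the thermodynamic isomer should the closure reverse. The silyl ethers make the other arenes poorer carbon nucleophiles than free phenols, and low temperature and a short reaction time are meant to keep the cation from closing a seven-membered ring on carbon.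

Step 24
Reactants: 29 (2S,3S)-4-(unit A)-3-(unit C)-2-(4-TIPSO-phenyl)-2,3-dihydrobenzofuran-6-ol
Product: 30 CNP0099535.1, (2S,3S)-4-{(2R,3R)-4-[(E)-3,4-dihydroxystyryl]-6-hydroxy-2-(4-hydroxyphenyl)-2,3-dihydrobenzofuran-3-yl}-3-{(2R,3R)-3-(3,5-dihydroxyphenyl)-6-hydroxy-2-(4-hydroxyphenyl)-2,3-dihydrobenzofuran-4-yl}-2-(4-hydroxyphenyl)-2,3-dihydrobenzofuran-6-ol
Conditions: n-Bu4NF/AcOH (1:1, 12 equiv), THF, 0 → 25 °C, argon
Reagents that add atoms: none
Why: Fluoride cleaves the nine aryl silyl ethers; buffering with acetic acid keeps the medium near neutral, so neither phenoxide-driven opening of the 2-(4-hydroxyphenyl) rings nor acid-induced cation chemistry of the stilbene should occur. Exclusion of air protects the catechol.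

## Compound list

1 | naringenin (racemic) | O=C1CC(c2ccc(O)cc2)Oc2cc(O)cc(O)c21 | starting material
2 | rac-5-hydroxy-7-TIPSO-2-(4-TIPSO-phenyl)chroman-4-one | O=C1CC(c2ccc(O[Si](C(C)C)(C(C)C)C(C)C)cc2)Oc2cc(O[Si](C(C)C)(C(C)C)C(C)C)cc(O)c21 | intermediate
3 | rac-4-oxo-7-TIPSO-2-(4-TIPSO-phenyl)chroman-5-yl triflate | O=C1CC(c2ccc(O[Si](C(C)C)(C(C)C)C(C)C)cc2)Oc2cc(O[Si](C(C)C)(C(C)C)C(C)C)cc(OS(=O)(=O)C(F)(F)F)c21 | intermediate
4 | (2R)-4-oxo-7-TIPSO-2-(4-TIPSO-phenyl)chroman-5-yl triflate | O=C1C[C@H](c2ccc(O[Si](C(C)C)(C(C)C)C(C)C)cc2)Oc2cc(O[Si](C(C)C)(C(C)C)C(C)C)cc(OS(=O)(=O)C(F)(F)F)c21 | intermediate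
5 | methyl (2R,3R)-6-TIPSO-2-(4-TIPSO-phenyl)-4-(triflyloxy)-2,3-dihydrobenzofuran-3-carboxylate (2,3-trans) | COC(=O)[C@@H]1c2c(OS(=O)(=O)C(F)(F)F)cc(O[Si](C(C)C)(C(C)C)C(C)C)cc2O[C@H]1c1ccc(O[Si](C(C)C)(C(C)C)C(C)C)cc1 | intermediate
6 | 3,4-dihydroxybenzaldehyde | O=Cc1ccc(O)c(O)c1 | starting material
7 | 3,4-bis(TIPSO)benzaldehyde | O=Cc1ccc(O[Si](C(C)C)(C(C)C)C(C)C)c(O[Si](C(C)C)(C(C)C)C(C)C)c1 | intermediate
8 | 3,4-bis(TIPSO)styrene | C=Cc1ccc(O[Si](C(C)C)(C(C)C)C(C)C)c(O[Si](C(C)C)(C(C)C)C(C)C)c1 | intermediate
9 | methyl (2R,3R)-4-[(E)-3,4-bis(TIPSO)styryl]-6-TIPSO-2-(4-TIPSO-phenyl)-2,3-dihydrobenzofuran-3-carboxylate (2,3-trans) | COC(=O)[C@@H]1c2c(/C=C/c3ccc(O[Si](C(C)C)(C(C)C)C(C)C)c(O[Si](C(C)C)(C(C)C)C(C)C)c3)cc(O[Si](C(C)C)(C(C)C)C(C)C)cc2O[C@H]1c1ccc(O[Si](C(C)C)(C(C)C)C(C)C)cc1 | intermediate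
10 | (2R,3R)-4-[(E)-3,4-bis(TIPSO)styryl]-6-TIPSO-2-(4-TIPSO-phenyl)-2,3-dihydrobenzofuran-3-carbaldehyde (2,3-trans) | O=C[C@@H]1c2c(/C=C/c3ccc(O[Si](C(C)C)(C(C)C)C(C)C)c(O[Si](C(C)C)(C(C)C)C(C)C)c3)cc(O[Si](C(C)C)(C(C)C)C(C)C)cc2O[C@H]1c1ccc(O[Si](C(C)C)(C(C)C)C(C)C)cc1 | intermediate
11 | (2R,3R)-3-formyl-6-TIPSO-2-(4-TIPSO-phenyl)-2,3-dihydrobenzofuran-4-yl triflate (2,3-trans) | O=C[C@@H]1c2c(OS(=O)(=O)C(F)(F)F)cc(O[Si](C(C)C)(C(C)C)C(C)C)cc2O[C@H]1c1ccc(O[Si](C(C)C)(C(C)C)C(C)C)cc1 | intermediate
12 | pentane-2,4-dione | CC(=O)CC(C)=O | starting material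
13 | 6-hydroxy-6-[(2R,3S)-6-TIPSO-2-(4-TIPSO-phenyl)-4-(triflyloxy)-2,3-dihydrobenzofuran-3-yl]hexane-2,4-dione (2,3-trans, both C6 epimers) | CC(=O)CC(=O)CC(O)[C@@H]1c2c(OS(=O)(=O)C(F)(F)F)cc(O[Si](C(C)C)(C(C)C)C(C)C)cc2O[C@H]1c1ccc(O[Si](C(C)C)(C(C)C)C(C)C)cc1 | intermediate
14 | 1-[(2R,3R)-6-TIPSO-2-(4-TIPSO-phenyl)-4-(triflyloxy)-2,3-dihydrobenzofuran-3-yl]hexane-1,3,5-trione (2,3-trans) | CC(=O)CC(=O)CC(=O)[C@@H]1c2c(OS(=O)(=O)C(F)(F)F)cc(O[Si](C(C)C)(C(C)C)C(C)C)cc2O[C@H]1c1ccc(O[Si](C(C)C)(C(C)C)C(C)C)cc1 | intermediate (not isolated)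
15 | (2R,3R)-3-(3,5-dihydroxyphenyl)-6-TIPSO-2-(4-TIPSO-phenyl)-2,3-dihydrobenzofuran-4-yl triflate (2,3-trans) | Oc1cc(O)cc([C@@H]2c3c(OS(=O)(=O)C(F)(F)F)cc(O[Si](C(C)C)(C(C)C)C(C)C)cc3O[C@H]2c2ccc(O[Si](C(C)C)(C(C)C)C(C)C)cc2)c1 | intermediate
16 | (2R,3R)-3-[3,5-bis(TIPSO)phenyl]-6-TIPSO-2-(4-TIPSO-phenyl)-2,3-dihydrobenzofuran-4-yl triflate (2,3-trans) | CC(C)[Si](Oc1cc(O[Si](C(C)C)(C(C)C)C(C)C)cc([C@@H]2c3c(OS(=O)(=O)C(F)(F)F)cc(O[Si](C(C)C)(C(C)C)C(C)C)cc3O[C@H]2c2ccc(O[Si](C(C)C)(C(C)C)C(C)C)cc2)c1)(C(C)C)C(C)C | intermediate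
17 | [(2R,3R)-3-[3,5-bis(TIPSO)phenyl]-6-TIPSO-2-(4-TIPSO-phenyl)-2,3-dihydrobenzofuran-4-yl]boronic acid (2,3-trans) | OB(O)c1cc(O[Si](C(C)C)(C(C)C)C(C)C)cc2c1[C@@H](c1cc(O[Si](C(C)C)(C(C)C)C(C)C)cc(O[Si](C(C)C)(C(C)C)C(C)C)c1)[C@H](c1ccc(O[Si](C(C)C)(C(C)C)C(C)C)cc1)O2 | intermediate
18 | 4-hydroxybenzaldehyde | O=Cc1ccc(O)cc1 | starting material
19 | 4-TIPSO-benzaldehyde | O=Cc1ccc(O[Si](C(C)C)(C(C)C)C(C)C)cc1 | intermediate
20 | rac-1-(4-TIPSO-phenyl)prop-2-en-1-ol | C=CC(O)c1ccc(O[Si](C(C)C)(C(C)C)C(C)C)cc1 | intermediate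
21 | rac-1-(1-methoxyprop-2-en-1-yl)-4-TIPSO-benzene | C=CC(OC)c1ccc(O[Si](C(C)C)(C(C)C)C(C)C)cc1 | intermediate
22 | but-3-en-2-one | C=CC(C)=O | starting material
23 | rac-(E)-5-methoxy-5-(4-TIPSO-phenyl)pent-3-en-2-one | CC(=O)/C=C/C(OC)c1ccc(O[Si](C(C)C)(C(C)C)C(C)C)cc1 | intermediate
24 | (4R)-5-methoxy-4-(unit C)-5-(4-TIPSO-phenyl)pentan-2-one (both C5 epimers) | CC(=O)C[C@@H](C(OC)c1ccc(O[Si](C(C)C)(C(C)C)C(C)C)cc1)c1cc(O[Si](C(C)C)(C(C)C)C(C)C)cc2c1[C@@H](c1cc(O[Si](C(C)C)(C(C)C)C(C)C)cc(O[Si](C(C)C)(C(C)C)C(C)C)c1)[C@H](c1ccc(O[Si](C(C)C)(C(C)C)C(C)C)cc1)O2 | intermediate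
25 | (6R)-7-methoxy-6-(unit C)-7-(4-TIPSO-phenyl)heptane-2,4-dione (both C7 epimers) | CC(=O)CC(=O)C[C@@H](C(OC)c1ccc(O[Si](C(C)C)(C(C)C)C(C)C)cc1)c1cc(O[Si](C(C)C)(C(C)C)C(C)C)cc2c1[C@@H](c1cc(O[Si](C(C)C)(C(C)C)C(C)C)cc(O[Si](C(C)C)(C(C)C)C(C)C)c1)[C@H](c1ccc(O[Si](C(C)C)(C(C)C)C(C)C)cc1)O2 | intermediate
26 | (7R)-1-hydroxy-8-methoxy-1-(unit A)-7-(unit C)-8-(4-TIPSO-phenyl)octane-3,5-dione (epimers at C1 and C8; unit A formally 2R,3S) | OC(CC(=O)CC(=O)C[C@@H](C(OC)c1ccc(O[Si](C(C)C)(C(C)C)C(C)C)cc1)c1cc(O[Si](C(C)C)(C(C)C)C(C)C)cc2c1[C@@H](c1cc(O[Si](C(C)C)(C(C)C)C(C)C)cc(O[Si](C(C)C)(C(C)C)C(C)C)c1)[C@H](c1ccc(O[Si](C(C)C)(C(C)C)C(C)C)cc1)O2)[C@@H]1c2c(/C=C/c3ccc(O[Si](C(C)C)(C(C)C)C(C)C)c(O[Si](C(C)C)(C(C)C)C(C)C)c3)cc(O[Si](C(C)C)(C(C)C)C(C)C)cc2O[C@H]1c1ccc(O[Si](C(C)C)(C(C)C)C(C)C)cc1 | intermediate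
27 | (7R)-8-methoxy-1-(unit A)-7-(unit C)-8-(4-TIPSO-phenyl)octane-1,3,5-trione (both C8 epimers; unit A 2R,3R) | O=C(CC(=O)CC(=O)C[C@@H](C(OC)c1ccc(O[Si](C(C)C)(C(C)C)C(C)C)cc1)c1cc(O[Si](C(C)C)(C(C)C)C(C)C)cc2c1[C@@H](c1cc(O[Si](C(C)C)(C(C)C)C(C)C)cc(O[Si](C(C)C)(C(C)C)C(C)C)c1)[C@H](c1ccc(O[Si](C(C)C)(C(C)C)C(C)C)cc1)O2)[C@@H]1c2c(/C=C/c3ccc(O[Si](C(C)C)(C(C)C)C(C)C)c(O[Si](C(C)C)(C(C)C)C(C)C)c3)cc(O[Si](C(C)C)(C(C)C)C(C)C)cc2O[C@H]1c1ccc(O[Si](C(C)C)(C(C)C)C(C)C)cc1 | intermediate (precursor of the key step)
28 | 4-[(1S)-2-methoxy-1-(unit C)-2-(4-TIPSO-phenyl)ethyl]-5-(unit A)benzene-1,3-diol (both epimers at the methoxy carbon; unit A 2R,3R) | Oc1cc(O)cc([C@@H]2c3c(/C=C/c4ccc(O[Si](C(C)C)(C(C)C)C(C)C)c(O[Si](C(C)C)(C(C)C)C(C)C)c4)cc(O[Si](C(C)C)(C(C)C)C(C)C)cc3O[C@H]2c2ccc(O[Si](C(C)C)(C(C)C)C(C)C)cc2)c1[C@@H](C(OC)c1ccc(O[Si](C(C)C)(C(C)C)C(C)C)cc1)c1cc(O[Si](C(C)C)(C(C)C)C(C)C)cc2c1[C@@H](c1cc(O[Si](C(C)C)(C(C)C)C(C)C)cc(O[Si](C(C)C)(C(C)C)C(C)C)c1)[C@H](c1ccc(O[Si](C(C)C)(C(C)C)C(C)C)cc1)O2 | intermediate (product of the key step)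
29 | (2S,3S)-4-(unit A)-3-(unit C)-2-(4-TIPSO-phenyl)-2,3-dihydrobenzofuran-6-ol (nona-O-TIPS ether of the target) | CC(C)[Si](Oc1ccc([C@H]2Oc3cc(O)cc([C@@H]4c5c(/C=C/c6ccc(O[Si](C(C)C)(C(C)C)C(C)C)c(O[Si](C(C)C)(C(C)C)C(C)C)c6)cc(O[Si](C(C)C)(C(C)C)C(C)C)cc5O[C@H]4c4ccc(O[Si](C(C)C)(C(C)C)C(C)C)cc4)c3[C@@H]2c2cc(O[Si](C(C)C)(C(C)C)C(C)C)cc3c2[C@@H](c2cc(O[Si](C(C)C)(C(C)C)C(C)C)cc(O[Si](C(C)C)(C(C)C)C(C)C)c2)[C@H](c2ccc(O[Si](C(C)C)(C(C)C)C(C)C)cc2)O3)cc1)(C(C)C)C(C)C | intermediate
30 | CNP0099535.1, (2S,3S)-4-{(2R,3R)-4-[(E)-3,4-dihydroxystyryl]-6-hydroxy-2-(4-hydroxyphenyl)-2,3-dihydrobenzofuran-3-yl}-3-{(2R,3R)-3-(3,5-dihydroxyphenyl)-6-hydroxy-2-(4-hydroxyphenyl)-2,3-dihydrobenzofuran-4-yl}-2-(4-hydroxyphenyl)-2,3-dihydrobenzofuran-6-ol | Oc1ccc([C@H]2Oc3cc(O)cc([C@@H]4c5c(/C=C/c6ccc(O)c(O)c6)cc(O)cc5O[C@H]4c4ccc(O)cc4)c3[C@@H]2c2cc(O)cc3c2[C@@H](c2cc(O)cc(O)c2)[C@H](c2ccc(O)cc2)O3)cc1 | target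

## Step count and risk

Total step count: 24. Longest linear sequence: 16 steps (steps 1–4, 9–13 and 18–24).

Steps least certain to work, each with one fallback:

Step 22 (key step). The C6 methylene of 27 is the least acidic and most hindered enolisable site, so its enolate may form too slowly; retro-Claisen cleavage of the triketone, or epimerisation and opening of ring A at C3 beside C1, could then overtake ring closure. Fallback: generate the C6 enolate regiospecifically by carbometalation instead of by deprotonation. The fallback sets out from 23. Its kinetic lithium enolate is acylated with N-methoxy-N-methylacetamide to give rac-(E)-7-methoxy-7-(4-TIPSO-phenyl)hept-5-ene-2,4-dione F1. The dianion of F1 is added to 10 to give (6E)-1-hydroxy-8-methoxy-1-(unit A)-8-(4-TIPSO-phenyl)oct-6-ene-3,5-dione F2, and Dess–Martin oxidation gives (6E)-8-methoxy-1-(unit A)-8-(4-TIPSO-phenyl)oct-6-ene-1,3,5-trione F3. Treatment of F3 with 17 and [Rh(OH)((S)-binap)]2 in dioxane/H2O should add the aryl group to the enone β-carbon and generate the rhodium enolate at C6, which closes onto the C1 carbonyl (tandem conjugate arylation–aldol cyclisation, known for keto-enones). Dehydration and enolisation then give 28, where the route is rejoined.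

Step 4. The electron-rich 2-aryl group may migrate instead of the benzo carbon (which has the electron-withdrawing triflate ortho to it), or iodobenzene may be lost by elimination to the flavone. Fallback: a Wolff ring contraction, in which only the benzo carbon can migrate. The fallback sets out from 4. Its lithium enolate (LiN(SiMe3)2, −78 °C; the C2–O bond is poorly aligned for β-elimination) is trifluoroacetylated with CF3CO2CH2CF3 to 4-oxo-7-TIPSO-2-(4-TIPSO-phenyl)-3-(trifluoroacetyl)chroman-5-yl triflate F4. Diazo transfer with MsN3 and Et3N removes the trifluoroacetyl group and gives 3-diazo-4-oxo-7-TIPSO-2-(4-TIPSO-phenyl)chroman-5-yl triflate F5, with C2 unchanged in space. Irradiation (365 nm) in MeOH gives the ketene and then the methyl ester as a cis/trans mixture, which DBU equilibrates to the trans ester 5.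

Step 18. The hindered, electron-rich boronic acid may undergo protodeboronation before transmetalation, or facial control may be eroded for the mismatched enantiomer of 23. Fallback: make the aryl–carbon bond by a Mizoroki–Heck reaction and set the stereocentre by reduction. The fallback sets out from 16. Heck coupling with 23 (Pd(OAc)2, P(o-tol)3, Et3N, DMF) should give (3Z)-5-methoxy-4-(unit C)-5-(4-TIPSO-phenyl)pent-3-en-2-one F6, its geometry fixed by syn insertion and syn elimination. Copper hydride conjugate reduction (Cu(OAc)2, one enantiomer of DTBM-SEGPHOS chosen on a model to give 4R, polymethylhydrosiloxane, t-BuOH) then leads back to 24.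

Step 20. The dianion may remove the hydrogen at C3 of 10 instead of adding (enolisation, then opening of the furan ring by loss of the aryloxide), or the adduct may undergo retro-aldol cleavage during work-up. Fallback: acylation at the ketone oxidation level instead of aldol plus oxidation. The fallback sets out from 9. Me2AlN(OMe)Me (from AlMe3 and MeNHOMe·HCl) converts it into (2R,3R)-4-[(E)-3,4-bis(TIPSO)styryl]-N-methoxy-N-methyl-6-TIPSO-2-(4-TIPSO-phenyl)-2,3-dihydrobenzofuran-3-carboxamide F7. Its α-hydrogen is far less acidic than that of the aldehyde, and its adduct with the dianion of 25 is a stable chelate, which on work-up gives 27 directly.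

Step 23. The new benzylic aryl ether may re-ionise under the acid and the cation be captured by carbon (the ortho position of the 3,5-disilyloxyphenyl ring of unit C, seven-membered ring), or the styryl alkene may be protonated. Fallback: reverse the order and close the ring without acid. The fallback sets out from 28. Desilylation with n-Bu4NF/AcOH gives 4-{(1S)-1-[(2R,3R)-3-(3,5-dihydroxyphenyl)-6-hydroxy-2-(4-hydroxyphenyl)-2,3-dihydrobenzofuran-4-yl]-2-(4-hydroxyphenyl)-2-methoxyethyl}-5-{(2R,3R)-4-[(E)-3,4-dihydroxystyryl]-6-hydroxy-2-(4-hydroxyphenyl)-2,3-dihydrobenzofuran-3-yl}benzene-1,3-diol F8. Warming F8 in aqueous MeCN with NaHCO3 under argon should expel methanol from the para-hydroxybenzylic ether to a para-quinone methide, which the adjacent phenol captures reversibly (oxa-conjugate addition, five-membered ring) to give the trans ring of 30 directly.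

Further compounds

F1 | step 22 | rac-(E)-7-methoxy-7-(4-TIPSO-phenyl)hept-5-ene-2,4-dione | CC(=O)CC(=O)/C=C/C(OC)c1ccc(O[Si](C(C)C)(C(C)C)C(C)C)cc1
F2 | step 22 | (6E)-1-hydroxy-8-methoxy-1-(unit A)-8-(4-TIPSO-phenyl)oct-6-ene-3,5-dione | OC(CC(=O)CC(=O)/C=C/C(OC)c1ccc(O[Si](C(C)C)(C(C)C)C(C)C)cc1)[C@@H]1c2c(/C=C/c3ccc(O[Si](C(C)C)(C(C)C)C(C)C)c(O[Si](C(C)C)(C(C)C)C(C)C)c3)cc(O[Si](C(C)C)(C(C)C)C(C)C)cc2O[C@H]1c1ccc(O[Si](C(C)C)(C(C)C)C(C)C)cc1
F3 | step 22 | (6E)-8-methoxy-1-(unit A)-8-(4-TIPSO-phenyl)oct-6-ene-1,3,5-trione | O=C(CC(=O)CC(=O)/C=C/C(OC)c1ccc(O[Si](C(C)C)(C(C)C)C(C)C)cc1)[C@@H]1c2c(/C=C/c3ccc(O[Si](C(C)C)(C(C)C)C(C)C)c(O[Si](C(C)C)(C(C)C)C(C)C)c3)cc(O[Si](C(C)C)(C(C)C)C(C)C)cc2O[C@H]1c1ccc(O[Si](C(C)C)(C(C)C)C(C)C)cc1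
F4 | step 4 | 4-oxo-7-TIPSO-2-(4-TIPSO-phenyl)-3-(trifluoroacetyl)chroman-5-yl triflate (C2 as in 4) | O=C1C(C(=O)C(F)(F)F)[C@H](c2ccc(O[Si](C(C)C)(C(C)C)C(C)C)cc2)Oc2cc(O[Si](C(C)C)(C(C)C)C(C)C)cc(OS(=O)(=O)C(F)(F)F)c21
F5 | step 4 | 3-diazo-4-oxo-7-TIPSO-2-(4-TIPSO-phenyl)chroman-5-yl triflate (C2 as in 4) | O=C1C(=[N+]=[N-])[C@H](c2ccc(O[Si](C(C)C)(C(C)C)C(C)C)cc2)Oc2cc(O[Si](C(C)C)(C(C)C)C(C)C)cc(OS(=O)(=O)C(F)(F)F)c21
F6 | step 18 | (3Z)-5-methoxy-4-(unit C)-5-(4-TIPSO-phenyl)pent-3-en-2-one | CC(=O)/C=C(\C(OC)c1ccc(O[Si](C(C)C)(C(C)C)C(C)C)cc1)c1cc(O[Si](C(C)C)(C(C)C)C(C)C)cc2c1[C@@H](c1cc(O[Si](C(C)C)(C(C)C)C(C)C)cc(O[Si](C(C)C)(C(C)C)C(C)C)c1)[C@H](c1ccc(O[Si](C(C)C)(C(C)C)C(C)C)cc1)O2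
F7 | step 20 | (2R,3R)-4-[(E)-3,4-bis(TIPSO)styryl]-N-methoxy-N-methyl-6-TIPSO-2-(4-TIPSO-phenyl)-2,3-dihydrobenzofuran-3-carboxamide | CON(C)C(=O)[C@@H]1c2c(/C=C/c3ccc(O[Si](C(C)C)(C(C)C)C(C)C)c(O[Si](C(C)C)(C(C)C)C(C)C)c3)cc(O[Si](C(C)C)(C(C)C)C(C)C)cc2O[C@H]1c1ccc(O[Si](C(C)C)(C(C)C)C(C)C)cc1
F8 | step 23 | fully desilylated seco-phenol with the benzylic methyl ether (both epimers at the methoxy carbon) | Oc1cc(O)cc([C@@H]2c3c(/C=C/c4ccc(O)c(O)c4)cc(O)cc3O[C@H]2c2ccc(O)cc2)c1[C@@H](C(OC)c1ccc(O)cc1)c1cc(O)cc2c1[C@@H](c1cc(O)cc(O)c1)[C@H](c1ccc(O)cc1)O2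
A1 | alternative 1 | (2R)-7-methoxy-2-(4-methoxyphenyl)-4-oxochroman-5-yl triflate | O=C1C[C@H](c2ccc(OC)cc2)Oc2cc(OC)cc(OS(=O)(=O)C(F)(F)F)c21
A2 | alternative 1 | methyl trans-(2R,3R)-6-methoxy-2-(4-methoxyphenyl)-4-(triflyloxy)-2,3-dihydrobenzofuran-3-carboxylate | COC(=O)[C@@H]1c2c(OS(=O)(=O)C(F)(F)F)cc(OC)cc2O[C@H]1c1ccc(OC)cc1
A3 | alternative 2 | octa-O-methyl tris-dihydrobenzofuran with chloride in place of the styryl group | COc1ccc([C@H]2Oc3cc(OC)cc([C@@H]4c5c(Cl)cc(OC)cc5O[C@H]4c4ccc(OC)cc4)c3[C@@H]2c2cc(OC)cc3c2[C@@H](c2cc(OC)cc(OC)c2)[C@H](c2ccc(OC)cc2)O3)cc1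
A4 | alternative 3 | octa-O-methyl tris-dihydrobenzofuran with a TIPS-oxymethyl group at C4 of ring A and both outer rings cis | COc1ccc([C@H]2Oc3cc(OC)cc([C@@H]4c5c(CO[Si](C(C)C)(C(C)C)C(C)C)cc(OC)cc5O[C@@H]4c4ccc(OC)cc4)c3[C@@H]2c2cc(OC)cc3c2[C@@H](c2cc(OC)cc(OC)c2)[C@@H](c2ccc(OC)cc2)O3)cc1
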